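**Retrosynthetic overview**

1. C4–OH is introduced last by allylic hydroxylation of the 5(16)-methylene; C6–Cl comes by Appel inversion of a C6 alcohol set by hydroxyl-directed reduction of a macrocyclic enone; the ten-membered ring is closed at C5–C6 by a Nozaki–Hiyama–Kishi reaction.
2. The east γ-lactone (C7/C8/C17/C19) comes from iodolactonization of a C8 vinyl carbinol; the 11,20-epoxide forms when a γ-lactone template (C8 carbonyl, ring O on C11) is opened and the freed C11 alkoxide closes onto C20–OTs.
3. Key disconnection: C11–C12 and C1–C14. Ring A is made from a 2-silyloxyfuran (C8–C9–C10–C11–O, with C1 as a thioester side chain on C10) and acrolein (C12–C13–C14) by a one-pot Mukaiyama–Michael/aldol annulation; the furanone then relays C10–H and C9–O.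
4. Enabling feature: in ring A the quaternary carbons C11 (epoxide O, C20) and C1 (C15, C2) sit 1,3 across C10, and C14 carries oxygen. C11 can therefore be the γ-carbon and C1 the exocyclic vinylogous α-carbon of one butenolide, both nucleophilic toward a 1,3-bis-electrophile.
5. Ring order: furanone template → ring A → epoxide (template opened) → east γ-lactone → ten-membered ring.

Key step: step 4

Assumption: atoms are numbered as in the briarane skeleton (ring A = C1, C10–C14; ten-membered ring = C1–C10; C15 = methyl on C1; C16 = exocyclic CH2; C20 = epoxide CH2; lactone = C7, C8, C17, C19), and the catalyst enantiomer written in step 12 is that expected from the usual facial models (the antipode would be taken if the sense proved opposite).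

**Route**

Step 1
Reactants: 1 (tert-butyldimethylsilyloxy)acetaldehyde; 2 methyl propiolate
Product: 3 methyl 5-(tert-butyldimethylsilyloxy)-4-hydroxypent-2-ynoate (racemic)
Conditions: LiN(SiMe3)2, THF, −78 °C; AcOH
Reagents that add atoms: none
Why: 1,2-addition of the lithium acetylide of the propiolate to the aldehyde; the carbinol centre (future C11) is racemic and is flattened again in furan 8.

Step 2
Reactants: 3 methyl 5-(tert-butyldimethylsilyloxy)-4-hydroxypent-2-ynoate; 4 2,2,5-trimethyl-1,3-dioxane-4,6-dione
Product: 7 thioester butenolide S-ethyl 2-[2-(tert-butyldimethylsilyloxymethyl)-5-oxo-2,5-dihydrofuran-3-yl]propanethioate (stereoisomer mixture), via Meldrum adduct 5 (not isolated), via malonic half thioester 6 (not isolated)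
Conditions: Et3N (cat.), MeCN, 60 °C; then EtSH, sealed tube, 80 °C
Reagents that add atoms: ethanethiol CCS
Why: Michael addition of the Meldrum's acid anion to the ynoate β-carbon and lactonization of the γ-hydroxy enoate give the butenolide, then thiolysis of the dioxanedione and decarboxylation leave the thioester; C11 and C1 are both epimerizable here and are reset in step 4.

Step 3
Reactants: 7 thioester butenolide
Product: 8 silyloxyfuran S-ethyl 2-[5-(tert-butyldimethylsilyloxy)-2-(tert-butyldimethylsilyloxymethyl)furan-3-yl]propanethioate (racemic at C1)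
Conditions: TBSOTf, Et3N, CH2Cl2, 0 °C
Reagents that add atoms: tert-butyldimethylsilyl triflate CC(C)(C)[Si](C)(C)OS(=O)(=O)C(F)(F)F
Why: soft enolization (silyl triflate/amine) of the butenolide should give the aromatic 2-silyloxyfuran as the thermodynamic silyl dienol ether, making C11 sp2.

Step 4
Reactants: 8 silyloxyfuran; 9 acrolein
Product: 11 annulation product (bicyclic butenolide thioester: ring A fused to the furanone at C10–C11; C14–OH cis to the thioester), via Michael aldehyde 10 (not isolated)
Conditions: cis-5-benzyl-2-tert-butyl-3-methylimidazolidin-4-one·2,4-dinitrobenzoic acid (20 mol%, using the enantiomer that gives (11R)-10), H2O (2 equiv), CH2Cl2, −40 °C; then LiCl, DBU (cat.), MeCN, −40 → 0 °C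
Reagents that add atoms: none
Why: Iminium activation of acrolein lets the furan attack through its α-carbon bearing CH2OTBS (C11) in a Mukaiyama–Michael reaction that forms C11–C12 and, after hydrolysis of the silyloxocarbenium ion and the enamine, gives aldehyde 10 with the butenolide restored; LiCl/DBU then removes the C1–H (alpha to the thioester and vinylogous to the lactone carbonyl) and the lithium dienolate adds to the aldehyde to form C1–C14. The closest known reaction types are the organocatalytic Mukaiyama–Michael addition of 5-substituted 2-silyloxyfurans to enals, which tolerates a quaternary γ-carbon, and the soft-enolization aldol addition of thioester carbanions to tethered aldehydes. Ring A is closed by a 6-(enolexo)-exo-trig aldol; attack through C1 gives the fused and still conjugated butenolide, whereas attack through C9 would give a strained bridged bicycle. C11 is set by the catalyst (one face of the iminium ion is shielded by the benzyl group); C1 is racemic in 8 and epimeric in 10 and is fixed only in the planar dienolate, where the thioester turns away from the quaternary C11 toward C9–H, so the chain on C11 delivers the aldehyde to the face that leaves the thioester cis to the lactone oxygen and the methyl cis to C20; C14 follows from a lithium-bridged closed chair transition state with the enolate oxygen syn to C10, which puts the new hydroxyl cis to the thioester. The step needs site selectivity for the furan α-carbon over the β-carbon (secured by its vinylogous relation to the silyloxy group), C1 over C9 in the aldol (secured by ring strain and conjugation) and aldol over acyl transfer to the thioester (secured by low temperature and lithium chelation of the aldolate), and it funnels all stereoisomers of 7/8 into one product.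

Step 5
Reactants: 11 annulation product
Product: 12 trans-fused saturated lactone (C10–H cis to C14–OH)
Conditions: H2 (1 atm), [Ir(cod)(PCy3)(py)]PF6 (5 mol%), CH2Cl2, 23 °C
Reagents that add atoms: none
Why: hydroxyl-directed homogeneous hydrogenation, in which the axial C14–OH binds the cationic iridium and delivers H2 to its own face of the C9=C10 alkene (the other face is blocked by the axial C15 and C20 groups), setting C10.

Step 6
Reactants: 12 trans-fused saturated lactone
Product: 13 diol lactone (C20–OH and C14–OH free)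
Conditions: HF·pyridine, pyridine, THF, 0 °C
Reagents that add atoms: none
Why: fluoride cleavage of the only silyl ether (primary) frees C20–OH without touching lactone or thioester.

Step 7
Reactants: 13 diol lactone
Product: 14 C20 tosylate
Conditions: TsCl, pyridine, DMAP (cat.), CH2Cl2, 0 → 23 °C
Reagents that add atoms: p-toluenesulfonyl chloride Cc1ccc(cc1)S(=O)(=O)Cl
Why: selective sulfonylation of the primary hydroxyl over the hindered axial secondary C14–OH.

Step 8
Reactants: 14 C20 tosylate
Product: 15 C9-hydroxy lactone (C9–OH cis to C10–H)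
Conditions: KN(SiMe3)2 (2.2 equiv), THF, −78 °C; 2-(phenylsulfonyl)-3-phenyloxaziridine; AcOH
Reagents that add atoms: 2-(phenylsulfonyl)-3-phenyloxaziridine O=S(=O)(c1ccccc1)N1OC1c1ccccc1
Why: hydroxylation of the lactone enolate (the C14 alkoxide is carried as a spectator) by the N-sulfonyloxaziridine, which should approach C9 anti to the quaternary C1 on the neighbouring C10.

Step 9
Reactants: 15 C9-hydroxy lactone
Product: 16 bis(triethylsilyl) ether (C9 and C14)
Conditions: Et3SiOTf, 2,6-lutidine, CH2Cl2, −78 → 0 °C
Reagents that add atoms: triethylsilyl triflate CC[Si](CC)(CC)OS(=O)(=O)C(F)(F)F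
Why: silylation of both secondary hydroxyls; the C9 silyl ether is also the non-chelating group needed in step 16.

Step 10
Reactants: 16 bis(triethylsilyl) ether
Product: 17 C2 aldehyde
Conditions: Et3SiH, Pd/C (10 mol%), acetone, 23 °C
Reagents that add atoms: none
Why: Fukuyama reduction, in which palladium inserts into the C–S bond and the silane delivers hydride; lactone, tosylate and silyl ethers are inert.

Step 11
Reactants: 18 3-bromobut-3-en-1-ol
Product: 19 2-bromo-4-iodobut-1-ene
Conditions: I2, PPh3, imidazole, CH2Cl2, 0 °C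
Reagents that add atoms: iodine II
Why: Appel-type iodination of a primary alcohol.

Step 12
Reactants: 17 C2 aldehyde; 19 2-bromo-4-iodobut-1-ene
Product: 21 C2 carbinol carrying the C3–C5 arm (2-bromoallyl terminus), via bis(3-bromobut-3-enyl)zinc 20 (not isolated)
Conditions: 19, Et2Zn, CuI (cat.), 50 °C, then vacuum; 17, Ti(OiPr)4, (1R,2R)-1,2-bis(trifluoromethanesulfonamido)cyclohexane (8 mol%), toluene, −20 °C; aq. HCl
Reagents that add atoms: none
Why: iodine–zinc exchange gives the dialkylzinc, which adds to the non-enolizable aldehyde in a titanium/bis-sulfonamide-catalysed asymmetric alkylation; reagent control should deliver the alkyl group to the Si face and set C2, while zinc reagents leave lactone, tosylate and vinyl bromide alone.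

Step 13
Reactants: 21 C2 carbinol
Product: 22 tris(triethylsilyl) ether
Conditions: Et3SiOTf, 2,6-lutidine, CH2Cl2, −78 → 0 °C
Reagents that add atoms: triethylsilyl triflate CC[Si](CC)(CC)OS(=O)(=O)C(F)(F)F
Why: silylation of the hindered C2–OH so that all three future acetate positions carry the same group.

Step 14
Reactants: 22 tris(triethylsilyl) ether
Product: 24 epoxy Weinreb amide, via hydroxy tosylate Weinreb amide 23 (not isolated)
Conditions: MeNHOMe·HCl, iPrMgCl, THF, −20 → 23 °C
Reagents that add atoms: N,O-dimethylhydroxylamine hydrochloride CNOC.Cl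
Why: aminolysis of the lactone by the magnesium amide opens the template, and the released tertiary C11 alkoxide displaces the neighbouring primary tosylate (3-exo-tet, retention at C11), so the former lactone oxygen becomes the epoxide oxygen and the opening is irreversible.

Step 15
Reactants: 24 epoxy Weinreb amide; 25 vinylmagnesium bromide
Product: 26 C8 vinyl ketone
Conditions: CH2=CHMgBr, THF, −40 → 0 °C; AcOH
Reagents that add atoms: none
Why: Weinreb ketone synthesis, in which the chelated tetrahedral intermediate prevents over-addition; cold acidic quench avoids amine conjugate addition.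

Step 16
Reactants: 26 C8 vinyl ketone; 27 tert-butyl propionate
Product: 28 tertiary carbinol (aldol adduct; C8 and C17 set)
Conditions: 27, LiN(iPr)2, THF–DMPU, −78 °C (enolate with methyl cis to OLi); CeCl3; then 26; AcOH
Reagents that add atoms: none
Why: aldol addition of the cerium ester enolate (clean 1,2-addition to the enone); attack anti to the non-chelating C9–OSiEt3 bond (polar non-chelation model) sets C8, and a closed chair transition state with the C9 branch equatorial gives the syn relation that sets C17.

Step 17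
Reactants: 28 tertiary carbinol
Product: 29 tetraol (C2, C9, C14 and C8 hydroxyls free)
Conditions: HF·pyridine, pyridine, THF, 0 → 23 °C
Reagents that add atoms: none
Why: buffered fluoride removes the three triethylsilyl ethers while epoxide, tert-butyl ester and vinyl bromide should survive.

Step 18
Reactants: 29 tetraol
Product: 30 triacetate (C2, C9, C14)
Conditions: Ac2O, pyridine, DMAP (cat.), CH2Cl2, 23 °C
Reagents that add atoms: acetic anhydride CC(=O)OC(C)=O
Why: acylation of the three secondary hydroxyls; the hindered tertiary C8–OH should not react under these conditions.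

Step 19
Reactants: 30 triacetate
Product: 31 iodolactone (C7 set; CH2I cis to C8–OH)
Conditions: I2, NaHCO3, MeCN, 0 °C
Reagents that add atoms: iodine II
Why: iodolactonization, in which the ester carbonyl oxygen opens the iodonium ion at C7 (5-exo) with loss of isobutene; the hydroxyl-in-plane conformer of the 3-hydroxy-4-alkenoate is known to give the cis hydroxy/iodomethyl lactone under kinetic conditions.

Step 20
Reactants: 31 iodolactone
Product: 32 lactone aldehyde (C6 aldehyde)
Conditions: Me3NO, DMSO, 50 °C
Reagents that add atoms: trimethylamine N-oxide C[N+](C)(C)[O-]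
Why: Kornblum-type oxidation, in which the N-oxide oxygen displaces iodide and loss of trimethylamine gives the aldehyde under neutral conditions.

Step 21
Reactants: 32 lactone aldehyde
Product: 33 macrocyclic allylic alcohol (ten-membered ring; C6 epimers)
Conditions: CrCl2, NiCl2 (cat.), DMSO–THF, 23 °C, high dilution
Reagents that add atoms: none
Why: Nozaki–Hiyama–Kishi reaction, in which nickel inserts into the vinyl bromide and the vinylchromium adds to the aldehyde, closing the ten-membered ring and creating the 5(16)-methylene; the C6 configuration is not relied on here and is reset in steps 22 and 23.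

Step 22
Reactants: 33 macrocyclic allylic alcohol
Product: 34 macrocyclic enone (C6 ketone)
Conditions: Dess–Martin periodinane, pyridine, CH2Cl2, 0 °C
Reagents that add atoms: none
Why: oxidation of the allylic alcohol converges both C6 epimers to one enone.

Step 23
Reactants: 34 macrocyclic enone
Product: 35 6-epi alcohol (C6–OH anti to C8–OH)
Conditions: Me4NBH(OAc)3, MeCN–AcOH, −30 °C
Reagents that add atoms: none
Why: Evans–Saksena reduction, in which the tertiary C8–OH binds the borohydride and delivers hydride intramolecularly to C6 in 1,2 fashion to give the 1,3-anti alcohol, the configuration opposite to that of the chloride.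

Step 24
Reactants: 35 6-epi alcohol
Product: 36 6-chloro compound (4-deoxy target)
Conditions: PPh3, hexachloroacetone, CH2Cl2, 0 °C
Reagents that add atoms: hexachloroacetone O=C(C(Cl)(Cl)Cl)C(Cl)(Cl)Cl
Why: Appel-type chlorination, SN2 displacement of the alkoxyphosphonium with inversion at C6 under conditions known to suppress allylic transposition; the tertiary C8–OH does not react.

Step 25
Reactants: 36 6-chloro compound
Product: 37 CNP0312034.1 (target)
Conditions: SeO2 (cat.), tBuOOH, CH2Cl2, 0 → 23 °C
Reagents that add atoms: tert-butyl hydroperoxide CC(C)(C)OO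
Why: allylic hydroxylation by SeO2 (ene reaction at the exocyclic methylene, then [2,3]-sigmatropic shift) returns the 5(16)-alkene and places OH at C4, the only allylic CH2 (C6–H is deactivated by chlorine); attack on the outer face of the ten-membered ring is expected to give the C4 configuration shown.

**Compound list**

1 | (tert-butyldimethylsilyloxy)acetaldehyde | O=CCO[Si](C)(C)C(C)(C)C | starting material
2 | methyl propiolate | C#CC(=O)OC | starting material
3 | methyl 5-(tert-butyldimethylsilyloxy)-4-hydroxypent-2-ynoate (racemic) | COC(=O)C#CC(O)CO[Si](C)(C)C(C)(C)C | intermediate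
4 | 2,2,5-trimethyl-1,3-dioxane-4,6-dione (methyl Meldrum's acid) | CC1C(=O)OC(C)(C)OC1=O | starting material
5 | Meldrum adduct: 5-[2-(tert-butyldimethylsilyloxymethyl)-5-oxo-2,5-dihydrofuran-3-yl]-2,2,5-trimethyl-1,3-dioxane-4,6-dione (racemic) | CC1(C(=O)OC(C)(C)OC1=O)C1=CC(=O)OC1CO[Si](C)(C)C(C)(C)C | intermediate
6 | malonic half thioester: 3-(ethylsulfanyl)-2-methyl-3-oxo-2-[2-(tert-butyldimethylsilyloxymethyl)-5-oxo-2,5-dihydrofuran-3-yl]propanoic acid (stereoisomer mixture) | CCSC(=O)C(C)(C(=O)O)C1=CC(=O)OC1CO[Si](C)(C)C(C)(C)C | intermediate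
7 | thioester butenolide: S-ethyl 2-[2-(tert-butyldimethylsilyloxymethyl)-5-oxo-2,5-dihydrofuran-3-yl]propanethioate (stereoisomer mixture) | CCSC(=O)C(C)C1=CC(=O)OC1CO[Si](C)(C)C(C)(C)C | intermediate
8 | silyloxyfuran: S-ethyl 2-[5-(tert-butyldimethylsilyloxy)-2-(tert-butyldimethylsilyloxymethyl)furan-3-yl]propanethioate (racemic at C1) | CCSC(=O)C(C)c1cc(O[Si](C)(C)C(C)(C)C)oc1CO[Si](C)(C)C(C)(C)C | intermediate
9 | acrolein | C=CC=O | starting material
10 | Michael aldehyde: butenolide with quaternary C11 carrying CH2OTBS and 3-oxopropyl (C11 defined, C1 epimers) | O=CCC[C@@]1(CO[Si](C)(C)C(C)(C)C)OC(=O)C=C1C(C)C(=O)SCC | intermediate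
11 | annulation product: ring A fused to the 2(5H)-furanone at C10–C11; C1 bears methyl and C(=O)SEt; C14–OH cis to the thioester and to the ring oxygen on C11; C11 bears CH2OTBS | CCSC(=O)[C@@]1(C)[C@@H](O)CC[C@@]2(CO[Si](C)(C)C(C)(C)C)OC(=O)C=C12 | intermediate
12 | trans-fused saturated lactone (C10–H cis to C14–OH) | CCSC(=O)[C@@]1(C)[C@@H](O)CC[C@@]2(CO[Si](C)(C)C(C)(C)C)OC(=O)C[C@H]12 | intermediate
13 | diol lactone (C20–OH free) | CCSC(=O)[C@@]1(C)[C@@H](O)CC[C@@]2(CO)OC(=O)C[C@H]12 | intermediate
14 | C20 tosylate | CCSC(=O)[C@@]1(C)[C@@H](O)CC[C@@]2(COS(=O)(=O)c3ccc(C)cc3)OC(=O)C[C@H]12 | intermediate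
15 | C9-hydroxy lactone (C9–OH cis to C10–H, trans to C1) | CCSC(=O)[C@@]1(C)[C@@H](O)CC[C@@]2(COS(=O)(=O)c3ccc(C)cc3)OC(=O)[C@@H](O)[C@H]12 | intermediate
16 | bis(triethylsilyl) ether (C9, C14) | CCSC(=O)[C@@]1(C)[C@@H](O[Si](CC)(CC)CC)CC[C@@]2(COS(=O)(=O)c3ccc(C)cc3)OC(=O)[C@@H](O[Si](CC)(CC)CC)[C@H]12 | intermediate
17 | C2 aldehyde | O=C[C@@]1(C)[C@@H](O[Si](CC)(CC)CC)CC[C@@]2(COS(=O)(=O)c3ccc(C)cc3)OC(=O)[C@@H](O[Si](CC)(CC)CC)[C@H]12 | intermediate
18 | 3-bromobut-3-en-1-ol | C=C(Br)CCO | starting material
19 | 2-bromo-4-iodobut-1-ene | C=C(Br)CCI | intermediate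
20 | bis(3-bromobut-3-enyl)zinc | C=C(Br)CC[Zn]CCC(Br)=C | intermediate
21 | C2 carbinol (C2 as in the target) with the 3-bromobut-3-enyl arm (C3–C5, C16) | C=C(Br)CC[C@H](O)[C@@]1(C)[C@@H](O[Si](CC)(CC)CC)CC[C@@]2(COS(=O)(=O)c3ccc(C)cc3)OC(=O)[C@@H](O[Si](CC)(CC)CC)[C@H]12 | intermediate
22 | tris(triethylsilyl) ether (C2, C9, C14) | C=C(Br)CC[C@H](O[Si](CC)(CC)CC)[C@@]1(C)[C@@H](O[Si](CC)(CC)CC)CC[C@@]2(COS(=O)(=O)c3ccc(C)cc3)OC(=O)[C@@H](O[Si](CC)(CC)CC)[C@H]12 | intermediate
23 | hydroxy tosylate Weinreb amide (lactone opened; C11–OH, C20–OTs) | C=C(Br)CC[C@H](O[Si](CC)(CC)CC)[C@@]1(C)[C@@H](O[Si](CC)(CC)CC)CC[C@](O)(COS(=O)(=O)c2ccc(C)cc2)[C@@H]1[C@H](O[Si](CC)(CC)CC)C(=O)N(C)OC | intermediate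
24 | epoxy Weinreb amide (11,20-epoxide in place) | C=C(Br)CC[C@H](O[Si](CC)(CC)CC)[C@@]1(C)[C@@H](O[Si](CC)(CC)CC)CC[C@]2(CO2)[C@@H]1[C@H](O[Si](CC)(CC)CC)C(=O)N(C)OC | intermediate
25 | vinylmagnesium bromide | C=C[Mg]Br | starting material
26 | C8 vinyl ketone | C=C(Br)CC[C@H](O[Si](CC)(CC)CC)[C@@]1(C)[C@@H](O[Si](CC)(CC)CC)CC[C@]2(CO2)[C@@H]1[C@H](O[Si](CC)(CC)CC)C(=O)C=C | intermediate
27 | tert-butyl propionate | CCC(=O)OC(C)(C)C | starting material
28 | tertiary carbinol (C8–OH, C8 vinyl, C17 methyl, tert-butyl ester) | C=C(Br)CC[C@H](O[Si](CC)(CC)CC)[C@@]1(C)[C@@H](O[Si](CC)(CC)CC)CC[C@]2(CO2)[C@@H]1[C@H](O[Si](CC)(CC)CC)[C@](C=C)(O)[C@@H](C)C(=O)OC(C)(C)C | intermediate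
29 | tetraol | C=C(Br)CC[C@H](O)[C@@]1(C)[C@@H](O)CC[C@]2(CO2)[C@@H]1[C@H](O)[C@](C=C)(O)[C@@H](C)C(=O)OC(C)(C)C | intermediate
30 | triacetate (C2, C9, C14) | C=C(Br)CC[C@H](OC(C)=O)[C@@]1(C)[C@@H](OC(C)=O)CC[C@]2(CO2)[C@@H]1[C@H](OC(C)=O)[C@](C=C)(O)[C@@H](C)C(=O)OC(C)(C)C | intermediate
31 | iodolactone (γ-lactone C7/C8/C17/C19; C7 bears CH2I cis to C8–OH) | C=C(Br)CC[C@H](OC(C)=O)[C@@]1(C)[C@@H](OC(C)=O)CC[C@]2(CO2)[C@@H]1[C@H](OC(C)=O)[C@]1(O)[C@@H](C)C(=O)O[C@H]1CI | intermediate
32 | lactone aldehyde (C6 = CHO) | C=C(Br)CC[C@H](OC(C)=O)[C@@]1(C)[C@@H](OC(C)=O)CC[C@]2(CO2)[C@@H]1[C@H](OC(C)=O)[C@]1(O)[C@@H](C)C(=O)O[C@H]1C=O | intermediate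
33 | macrocyclic allylic alcohol (mixture of C6 epimers; C6 left undefined) | C=C1CC[C@H](OC(C)=O)[C@@]2(C)[C@@H](OC(C)=O)CC[C@]3(CO3)[C@@H]2[C@H](OC(C)=O)[C@]2(O)[C@@H](C)C(=O)O[C@H]2C1O | intermediate
34 | macrocyclic enone (C6 ketone) | C=C1CC[C@H](OC(C)=O)[C@@]2(C)[C@@H](OC(C)=O)CC[C@]3(CO3)[C@@H]2[C@H](OC(C)=O)[C@]2(O)[C@@H](C)C(=O)O[C@H]2C1=O | intermediate
35 | 6-epi alcohol (C6–OH anti to C8–OH) | C=C1CC[C@H](OC(C)=O)[C@@]2(C)[C@@H](OC(C)=O)CC[C@]3(CO3)[C@@H]2[C@H](OC(C)=O)[C@]2(O)[C@@H](C)C(=O)O[C@H]2[C@@H]1O | intermediate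
36 | 6-chloro compound (4-deoxy target) | C=C1CC[C@H](OC(C)=O)[C@@]2(C)[C@@H](OC(C)=O)CC[C@]3(CO3)[C@@H]2[C@H](OC(C)=O)[C@]2(O)[C@@H](C)C(=O)O[C@H]2[C@H]1Cl | intermediate
37 | CNP0312034.1 | C=C1[C@H](O)C[C@H](OC(C)=O)[C@@]2(C)[C@@H](OC(C)=O)CC[C@]3(CO3)[C@@H]2[C@H](OC(C)=O)[C@]2(O)[C@@H](C)C(=O)O[C@H]2[C@H]1Cl | target

**Step count and risks**

Total: 25 steps. Longest linear sequence: 24 steps (steps 1–10 and 12–25; step 11 is a one-step branch).

Steps most likely to fail:

1. Step 4. Enantiofacial discrimination at the fully substituted furan carbon may be poor with the unsubstituted enal, and reversible aldol closure or acyl transfer to the thioester may erode the C1/C14 control. The fallback sets out from 8: the Mukaiyama–Michael stage is run with an achiral ammonium salt (pyrrolidinium trifluoroacetate) and the aldehyde is cyclized with LiCl/DBU as before, giving 11 together with the enantiomer of 11 F1; the antipodes are separated by preparative chromatography on a chiral stationary phase and the route is rejoined at 11.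

2. Step 21. Closure of the ten-membered ring may be outpaced by intermolecular coupling or by protonation of the vinylchromium species. The fallback sets out from 28: Bu4NF in DMF at 60 °C removes the silyl ethers and dehydrobrominates the 2-bromoalkene to give alkyne tetraol F2; acetylation as in step 18 gives alkyne triacetate F3, iodolactonization as in step 19 gives alkyne iodolactone F4, and N-oxide oxidation as in step 20 gives ynal F5. Ni(cod)2, a bulky N-heterocyclic carbene (IPr) and Et3SiH then effect a reductive alkyne–aldehyde macrocyclization with C–C bond formation at the internal alkyne carbon to give macrocyclic triethylsilyl ether F6, which HF·pyridine converts to 33.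

3. Step 25. The ene reaction may occur on the wrong face of the ring, or oxidation may run on to the ketone. The fallback sets out from 36: stoichiometric SeO2 in dioxane (or SeO2/tBuOOH followed by Dess–Martin periodinane) drives the oxidation to C4 enone F7, which is reduced in 1,2 fashion with NaBH4/CeCl3 at −78 °C (or with an oxazaborolidine/borane pair for reagent control) to give 37.

**Further compounds**

F1 | step 4 | enantiomer of 11 | CCSC(=O)[C@]1(C)[C@H](O)CC[C@]2(CO[Si](C)(C)C(C)(C)C)OC(=O)C=C12
F2 | step 21 | alkyne tetraol | C#CCC[C@H](O)[C@@]1(C)[C@@H](O)CC[C@]2(CO2)[C@@H]1[C@H](O)[C@](C=C)(O)[C@@H](C)C(=O)OC(C)(C)C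
F3 | step 21 | alkyne triacetate | C#CCC[C@H](OC(C)=O)[C@@]1(C)[C@@H](OC(C)=O)CC[C@]2(CO2)[C@@H]1[C@H](OC(C)=O)[C@](C=C)(O)[C@@H](C)C(=O)OC(C)(C)C
F4 | step 21 | alkyne iodolactone | C#CCC[C@H](OC(C)=O)[C@@]1(C)[C@@H](OC(C)=O)CC[C@]2(CO2)[C@@H]1[C@H](OC(C)=O)[C@]1(O)[C@@H](C)C(=O)O[C@H]1CI
F5 | step 21 | ynal | C#CCC[C@H](OC(C)=O)[C@@]1(C)[C@@H](OC(C)=O)CC[C@]2(CO2)[C@@H]1[C@H](OC(C)=O)[C@]1(O)[C@@H](C)C(=O)O[C@H]1C=O
F6 | step 21 | macrocyclic triethylsilyl ether (C6 epimers) | C=C1CC[C@H](OC(C)=O)[C@@]2(C)[C@@H](OC(C)=O)CC[C@]3(CO3)[C@@H]2[C@H](OC(C)=O)[C@]2(O)[C@@H](C)C(=O)O[C@H]2C1O[Si](CC)(CC)CC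
F7 | step 25 | C4 enone | C=C1C(=O)C[C@H](OC(C)=O)[C@@]2(C)[C@@H](OC(C)=O)CC[C@]3(CO3)[C@@H]2[C@H](OC(C)=O)[C@]2(O)[C@@H](C)C(=O)O[C@H]2[C@H]1Cl
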